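Daucane numbering: C1 methyl-bearing ring-fusion carbon, C4 isopropyl carbinol, C5 ring-fusion CH, C6 aroyloxy carbon, C7 CH2, C8=C9 alkene, C10 isovalerate carbon. With the C6 oxygen written as a C5=C6 enol ether, the seven-membered ring (C1, C5–C10) is a cyclohepta-1,4-diene, the product of a divinylcyclopropane rearrangement. A chromium methoxycarbene carrying the finished five-membered ring (C6 = carbene carbon, C1=C5 its alkene; C4 from (R)-terpinen-4-ol) cyclopropanates the terminal alkene of (E)-3-methylbuta-1,3-dienyl isovalerate; Cope rearrangement follows in the same flask. This formal (4+3) annulation makes C6–C7 and C1–C10, the C1 quaternary centre, the C10 stereocentre and the C6 oxidation level.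

Key step: step 7

Assumption: (R)-(−)-terpinen-4-ol of high enantiomeric purity and 4-[(tert-butyldimethylsilyl)oxy]benzoic acid are taken as catalogue compounds; ring A = cyclopentane C1–C5, ring B = cycloheptene C1, C5–C10.

Step 1
Reactants: 1 (R)-(−)-terpinen-4-ol
Product: 2 (R)-triethyl{[4-methyl-1-(propan-2-yl)cyclohex-3-en-1-yl]oxy}silane
Conditions: Et3SiOTf, 2,6-lutidine, CH2Cl2, 0 °C to rt
Reagents that add atoms: triethylsilyl trifluoromethanesulfonate, CC[Si](CC)(CC)OS(=O)(=O)C(F)(F)F
Why: Silyl triflate silylation of a hindered tertiary alcohol; the ether blocks elimination and acylation at the carbinol oxygen later on and leaves the stereocentre (future C4) untouched.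

Step 2
Reactants: 2 (R)-triethyl{[4-methyl-1-(propan-2-yl)cyclohex-3-en-1-yl]oxy}silane
Product: 4 (3R)-6-oxo-3-(propan-2-yl)-3-(triethylsilyloxy)heptanal, via secondary ozonide 3 (not isolated)
Conditions: O3, CH2Cl2, −78 °C; then PPh3, −78 °C to rt
Reagents that add atoms: ozone, [O-][O+]=O
Why: Ozonolysis with reductive work-up opens the cyclohexene between the future C1 (methyl ketone) and C6 (aldehyde) without involving the carbinol stereocentre.

Step 3
Reactants: 4 (3R)-6-oxo-3-(propan-2-yl)-3-(triethylsilyloxy)heptanal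
Product: 6 (5S)-2-methyl-5-(propan-2-yl)-5-(triethylsilyloxy)cyclopent-1-ene-1-carbaldehyde, via aldol adduct 5 (not isolated)
Conditions: piperidine (0.3 equiv), AcOH (0.3 equiv), toluene, 70 °C
Reagents that add atoms: none
Why: Amine-catalysed intramolecular aldol condensation, in which the aldehyde enamine (α-carbon = future C5) attacks the methyl ketone (future C1) in a 5-exo closure and dehydration gives the conjugated enal; the enamine pathway is the known way to steer 6-oxo aldehydes to 2-methylcyclopentenecarbaldehydes instead of acetylcyclopentenes.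

Step 4
Reactants: 6 (5S)-2-methyl-5-(propan-2-yl)-5-(triethylsilyloxy)cyclopent-1-ene-1-carbaldehyde
Product: 7 (5S)-2-methyl-5-(propan-2-yl)-5-(triethylsilyloxy)cyclopent-1-ene-1-carboxylic acid
Conditions: NaClO2, NaH2PO4, 2-methyl-2-butene, t-BuOH/H2O, 0 °C to rt
Reagents that add atoms: sodium chlorite, [Na+].[O-]Cl=O
Why: Pinnick oxidation should convert the hindered enal into the acid without touching the tetrasubstituted alkene or the silyl ether.

Step 5
Reactants: 7 (5S)-2-methyl-5-(propan-2-yl)-5-(triethylsilyloxy)cyclopent-1-ene-1-carboxylic acid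
Product: 10 pentacarbonyl{methoxy[(5S)-2-methyl-5-(propan-2-yl)-5-(triethylsilyloxy)cyclopent-1-en-1-yl]methylidene}chromium, via acid chloride 8 (not isolated), via sodium acylchromate 9 (not isolated)
Conditions: 1-chloro-N,N,2-trimethylprop-1-en-1-amine, CH2Cl2, 0 °C to rt, evaporate; Na2Cr(CO)5 [from Cr(CO)6 and NaC10H8 (sodium naphthalenide), THF, −78 °C], −78 to 0 °C; Me3OBF4, CH2Cl2, 0 °C
Reagents that add atoms: chromium hexacarbonyl (source of the Cr(CO)5 unit), O=C=[Cr](=C=O)(=C=O)(=C=O)(=C=O)=C=O; trimethyloxonium tetrafluoroborate, C[O+](C)C.F[B-](F)(F)F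
Why: Fischer carbene synthesis by the acid chloride route (neutral chlorination, acyl substitution by the pentacarbonylchromate dianion, O-methylation of the acylate), chosen because the route offers no alkenyllithium.

Step 6
Reactants: 11 3-methylbut-2-enal; 12 3-methylbutanoic anhydride
Product: 13 (E)-3-methylbuta-1,3-dien-1-yl 3-methylbutanoate
Conditions: Et3N, DMAP (cat.), neat, 90 °C; fractional distillation to the pure E isomer
Reagents that add atoms: none
Why: Dienol ester formation (γ-deprotonation of the enal and O-acylation of the dienolate) should give the 1-acyloxydiene that already carries the isovalerate, with the E enol ester as the expected major isomer.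

Step 7
Reactants: 10 pentacarbonyl{methoxy[(5S)-2-methyl-5-(propan-2-yl)-5-(triethylsilyloxy)cyclopent-1-en-1-yl]methylidene}chromium; 13 (E)-3-methylbuta-1,3-dien-1-yl 3-methylbutanoate
Product: 15 (1S,4S,10R)-6-methoxy-4-(triethylsilyloxy)dauca-5,8-dien-10-yl 3-methylbutanoate, via cis-divinylcyclopropane 14 (not isolated)
Conditions: 13 (5 equiv), THF, 90 °C, sealed tube, argon
Reagents that add atoms: none
Why: Thermal CO loss from 10 and coordination of the terminal C7=C8 alkene of 13 should give a chromacyclobutane that eliminates cyclopropane 14 (bonds C6–C7 and C6–C8), whose two alkenyl groups then undergo a 3,3-sigmatropic shift that makes C1–C10 as C6–C8 breaks, a trans-cyclopropane being expected to equilibrate to 14 through the doubly allylic, methoxy-stabilised diradical. The closest known reaction type is the formal (4+3) annulation of alkenyl(alkoxy) Fischer carbene complexes with 1,3-dienes by cyclopropanation and divinylcyclopropane (Cope) rearrangement. The three-membered ring closes by (2+1) carbene transfer and ring B by ring expansion of the cis-divinylcyclopropane through a boat transition state. In that boat the E enol ester points its oxygen outward and the ring A alkene is forced to point the C1 methyl inward, so the C10 oxygen should end up cis to C2 and trans to the C1 methyl. The absolute sense should follow from C4, because the diene-derived unit stacks on the ring A face that carries the silyloxy group and not on the one that carries the isopropyl group. The step needs site selectivity for the 1,1-disubstituted terminal alkene over the acyloxy-substituted one, which lower steric demand and the vinylogous donor effect of the ester oxygen at C7 should secure, and chemoselectivity against Diels–Alder addition to the carbene-bound alkene, which its tetrasubstitution should block.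

Step 8
Reactants: 15 (1S,4S,10R)-6-methoxy-4-(triethylsilyloxy)dauca-5,8-dien-10-yl 3-methylbutanoate
Product: 16 (1S,4S,5R,10R)-6-oxo-4-(triethylsilyloxy)dauc-8-en-10-yl 3-methylbutanoate
Conditions: oxalic acid, THF/H2O, 0 °C to rt
Reagents that add atoms: water, O
Why: Mild enol ether hydrolysis in which the rate-limiting protonation of C5 should occur on the ring A face anti to the C1 methyl and C4 isopropyl groups, giving the trans-fused ketone under kinetic control, while cold weak acid spares the tertiary silyl ether and the allylic ester and avoids C5 epimerisation.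

Step 9
Reactants: 16 (1S,4S,5R,10R)-6-oxo-4-(triethylsilyloxy)dauc-8-en-10-yl 3-methylbutanoate
Product: 17 (1S,4S,5S,6R,10R)-6-hydroxy-4-(triethylsilyloxy)dauc-8-en-10-yl 3-methylbutanoate
Conditions: LiBH(s-Bu)3 (L-Selectride), THF, −78 °C; then H2O
Reagents that add atoms: none
Why: Ketone reduction with a bulky hydride, which should approach C6 syn to H5 and away from the C1 methyl and the C4 isopropyl group on the other face, placing the new hydroxyl cis to C4; the esters are inert at −78 °C.

Step 10
Reactants: 17 (1S,4S,5S,6R,10R)-6-hydroxy-4-(triethylsilyloxy)dauc-8-en-10-yl 3-methylbutanoate; 18 4-[(tert-butyldimethylsilyl)oxy]benzoic acid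
Product: 20 (1S,4S,5S,6R,10R)-10-(3-methylbutanoyloxy)-4-(triethylsilyloxy)dauc-8-en-6-yl 4-[(tert-butyldimethylsilyl)oxy]benzoate, via mixed anhydride 19 (not isolated)
Conditions: 18, 2,4,6-trichlorobenzoyl chloride, Et3N, THF, rt; then 17, DMAP, toluene, 60 °C
Reagents that add atoms: none
Why: Yamaguchi esterification through the mixed anhydride should acylate the only free hydroxyl, the hindered secondary C6 alcohol, with retention of configuration.

Step 11
Reactants: 20 (1S,4S,5S,6R,10R)-10-(3-methylbutanoyloxy)-4-(triethylsilyloxy)dauc-8-en-6-yl 4-[(tert-butyldimethylsilyl)oxy]benzoate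
Product: 21 (1S,4S,5S,6R,10R)-4-hydroxy-10-(3-methylbutanoyloxy)dauc-8-en-6-yl 4-hydroxybenzoate (CNP0086724.4)
Conditions: HF·pyridine, pyridine, THF, 0 °C to rt
Reagents that add atoms: none
Why: Fluoride-mediated desilylation should cleave the aryl and the tertiary silyl ether in one operation and leave both carboxylic esters and the allylic system untouched.

Compound list
1 | (R)-(−)-terpinen-4-ol | CC1=CC[C@@](O)(C(C)C)CC1 | starting material
2 | (R)-triethyl{[4-methyl-1-(propan-2-yl)cyclohex-3-en-1-yl]oxy}silane | CC1=CC[C@@](O[Si](CC)(CC)CC)(C(C)C)CC1 | intermediate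
3 | secondary ozonide of 2 (1,2,4-trioxolane, mixture at the trioxolane carbons) | CC12CC[C@](O[Si](CC)(CC)CC)(C(C)C)CC(OO1)O2 | intermediate (not isolated)
4 | (3R)-6-oxo-3-(propan-2-yl)-3-(triethylsilyloxy)heptanal | CC(=O)CC[C@](O[Si](CC)(CC)CC)(C(C)C)CC=O | intermediate
5 | aldol adduct, 2-hydroxy-2-methyl-5-(propan-2-yl)-5-(triethylsilyloxy)cyclopentane-1-carbaldehyde (mixture at C1 and C2) | O=CC1[C@@](O[Si](CC)(CC)CC)(C(C)C)CCC1(C)O | intermediate (not isolated)
6 | (5S)-2-methyl-5-(propan-2-yl)-5-(triethylsilyloxy)cyclopent-1-ene-1-carbaldehyde | O=CC1=C(C)CC[C@]1(O[Si](CC)(CC)CC)C(C)C | intermediate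
7 | (5S)-2-methyl-5-(propan-2-yl)-5-(triethylsilyloxy)cyclopent-1-ene-1-carboxylic acid | OC(=O)C1=C(C)CC[C@]1(O[Si](CC)(CC)CC)C(C)C | intermediate
8 | acid chloride of 7 | ClC(=O)C1=C(C)CC[C@]1(O[Si](CC)(CC)CC)C(C)C | intermediate (not isolated)
9 | sodium pentacarbonyl(acyl)chromate from 8 | [Na+].O=C(C1=C(C)CC[C@]1(O[Si](CC)(CC)CC)C(C)C)[Cr-](=C=O)(=C=O)(=C=O)(=C=O)=C=O | intermediate (not isolated)
10 | pentacarbonyl{methoxy[(5S)-2-methyl-5-(propan-2-yl)-5-(triethylsilyloxy)cyclopent-1-en-1-yl]methylidene}chromium | COC(C1=C(C)CC[C@]1(O[Si](CC)(CC)CC)C(C)C)=[Cr](=C=O)(=C=O)(=C=O)(=C=O)=C=O | intermediate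
11 | 3-methylbut-2-enal | CC(C)=CC=O | starting material
12 | 3-methylbutanoic anhydride | CC(C)CC(=O)OC(=O)CC(C)C | starting material
13 | (E)-3-methylbuta-1,3-dien-1-yl 3-methylbutanoate | CC(C)CC(=O)O/C=C/C(C)=C | intermediate
14 | (E)-2-[(1R,2S)-2-methoxy-1-methyl-2-{(5S)-2-methyl-5-(propan-2-yl)-5-(triethylsilyloxy)cyclopent-1-en-1-yl}cyclopropyl]ethenyl 3-methylbutanoate (cyclopentenyl and acyloxyvinyl groups cis) | CO[C@@]1(C2=C(C)CC[C@]2(O[Si](CC)(CC)CC)C(C)C)C[C@]1(C)/C=C/OC(=O)CC(C)C | intermediate (not isolated)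
15 | (1S,4S,10R)-6-methoxy-4-(triethylsilyloxy)dauca-5,8-dien-10-yl 3-methylbutanoate (C10–O cis to C2, trans to the C1 methyl) | CC1=C[C@@H](OC(=O)CC(C)C)[C@@]2(C)CC[C@](O[Si](CC)(CC)CC)(C(C)C)C2=C(OC)C1 | intermediate
16 | (1S,4S,5R,10R)-6-oxo-4-(triethylsilyloxy)dauc-8-en-10-yl 3-methylbutanoate (trans ring fusion) | CC1=C[C@@H](OC(=O)CC(C)C)[C@@]2(C)CC[C@](O[Si](CC)(CC)CC)(C(C)C)[C@@H]2C(=O)C1 | intermediate
17 | (1S,4S,5S,6R,10R)-6-hydroxy-4-(triethylsilyloxy)dauc-8-en-10-yl 3-methylbutanoate | CC1=C[C@@H](OC(=O)CC(C)C)[C@@]2(C)CC[C@](O[Si](CC)(CC)CC)(C(C)C)[C@@H]2[C@H](O)C1 | intermediate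
18 | 4-[(tert-butyldimethylsilyl)oxy]benzoic acid | CC(C)(C)[Si](C)(C)Oc1ccc(cc1)C(O)=O | starting material
19 | 4-[(tert-butyldimethylsilyl)oxy]benzoic 2,4,6-trichlorobenzoic anhydride | CC(C)(C)[Si](C)(C)Oc1ccc(cc1)C(=O)OC(=O)c1c(Cl)cc(Cl)cc1Cl | intermediate (not isolated)
20 | (1S,4S,5S,6R,10R)-10-(3-methylbutanoyloxy)-4-(triethylsilyloxy)dauc-8-en-6-yl 4-[(tert-butyldimethylsilyl)oxy]benzoate | CC1=C[C@@H](OC(=O)CC(C)C)[C@@]2(C)CC[C@](O[Si](CC)(CC)CC)(C(C)C)[C@@H]2[C@H](OC(=O)c2ccc(O[Si](C)(C)C(C)(C)C)cc2)C1 | intermediate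
21 | (1S,4S,5S,6R,10R)-4-hydroxy-10-(3-methylbutanoyloxy)dauc-8-en-6-yl 4-hydroxybenzoate | CC1=C[C@@H](OC(=O)CC(C)C)[C@@]2(C)CC[C@](O)(C(C)C)[C@@H]2[C@H](OC(=O)c2ccc(O)cc2)C1 | target

Total step count: 11. Longest linear sequence: 10 steps (steps 1–5 and 7–11, from 1).

Steps most likely to fail

Step 7. Carbene transfer from the crowded complex to the only moderately nucleophilic dienyl ester may be outrun by thermal decomposition of 10. Part of the cyclopropanation may go to the acyloxy-substituted double bond. The inward C1 methyl slows the Cope step, and its face selection may be modest. The fallback sets out from 10 and 11 and comes back at 16: the four-carbon partner becomes an electron-rich silyloxydiene that reacts by a polar pathway at lower temperature, and the isovalerate is attached afterwards. Aldehyde 11 with Me3SiCl, Et3N and catalytic ZnCl2 should give (E)-trimethyl[(3-methylbuta-1,3-dien-1-yl)oxy]silane F1. F1 and 10 in THF at 25–50 °C should give, by attack of the terminal CH2 on the carbene carbon and the same reorganisation to the seven-membered ring, (1S,4S,10R)-6-methoxy-4-(triethylsilyloxy)-10-(trimethylsilyloxy)dauca-5,8-diene F2. Cold aqueous oxalic acid should hydrolyse the enol ether and the secondary trimethylsilyl ether to the C10 hydroxy ketone F3, and acylation of its C10 hydroxyl with 12, Et3N and DMAP should give 16.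

Step 5. Single-electron transfer from the chromate dianion to the conjugated, hindered acid chloride may lead to reduction or ketene formation in place of acyl substitution, and the crowded acylate may decompose on alkylation. The fallback sets out from 6 and comes back at 16: no chromium carbene is made, C6 is transferred as a rhodium-bound vinylcarbene that carries hydrogen, and the C6 oxygen is introduced afterwards under direction of the C4 hydroxyl. Enal 6 and 2-(trifluoromethyl)benzenesulfonohydrazide (THF, rt) should give the sulfonylhydrazone F4. With NaH, Rh2(OAc)4 (1 mol %) and 13 (5 equiv) in CH2Cl2 from −40 °C to rt, then toluene at 110 °C, F4 should pass through the alkenyldiazomethane F5 and the cis-divinylcyclopropane F6 to the C6-unsubstituted cycloheptadiene F7, with the same two ring bonds formed. n-Bu4NF should free the tertiary allylic alcohol F8. VO(acac)2 and t-BuOOH should epoxidise only the allylic C5=C6 alkene, syn to the hydroxyl, to give the epoxy alcohol F9. Cp2TiCl (from Cp2TiCl2 and Mn) with 1,4-cyclohexadiene should open the epoxide to the tertiary C5 radical and reduce it from the less hindered face to the 4,6-diol F10, which has H5 cis to the C4 hydroxyl and the 6-epi alcohol. Dess–Martin periodinane should give the hydroxy ketone F11, and Et3SiOTf with 2,6-lutidine at −78 °C should give 16.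

Step 8. Protonation of the enol ether may occur from the wrong face, or the β-silyloxy ketone may epimerise at C5 or lose the C4 silyloxy group by β-elimination in the acidic medium. The fallback sets out from 15 and comes back at 16: H5 is delivered intramolecularly from the C4 oxygen instead of from an external acid. n-Bu4NF on 15 should give the free tertiary alcohol F12, and HMe2SiCl with imidazole in DMF should give the dimethylsilyl ether F13. With Pt2[(CH2=CHSiMe2)2O]3 in toluene at 60 °C, a 5-endo intramolecular hydrosilylation should add silicon to C6 and hydrogen to C5 syn from the face of the C4 oxygen, giving the oxasilolane F14. Tamao oxidation (H2O2, KF, KHCO3, THF/MeOH) should convert the C6–Si bond into a hemiketal that collapses to the hydroxy ketone F11, the compound also reached in the fallback for step 5. Et3SiOTf with 2,6-lutidine at −78 °C should then give 16.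

Further compounds
F1 | step 7 | (E)-trimethyl[(3-methylbuta-1,3-dien-1-yl)oxy]silane | C[Si](C)(C)O/C=C/C(C)=C
F2 | step 7 | (1S,4S,10R)-6-methoxy-4-(triethylsilyloxy)-10-(trimethylsilyloxy)dauca-5,8-diene | CC1=C[C@@H](O[Si](C)(C)C)[C@@]2(C)CC[C@](O[Si](CC)(CC)CC)(C(C)C)C2=C(OC)C1
F3 | step 7 | (1S,4S,5R,10R)-10-hydroxy-4-(triethylsilyloxy)dauc-8-en-6-one | CC1=C[C@@H](O)[C@@]2(C)CC[C@](O[Si](CC)(CC)CC)(C(C)C)[C@@H]2C(=O)C1
F4 | step 5 | N'-[(E)-{(5S)-2-methyl-5-(propan-2-yl)-5-(triethylsilyloxy)cyclopent-1-en-1-yl}methylidene]-2-(trifluoromethyl)benzenesulfonohydrazide | FC(F)(F)c1ccccc1S(=O)(=O)N/N=C/C1=C(C)CC[C@]1(O[Si](CC)(CC)CC)C(C)C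
F5 | step 5 | {[(5S)-2-(diazomethyl)-3-methyl-1-(propan-2-yl)cyclopent-2-en-1-yl]oxy}triethylsilane | [N-]=[N+]=CC1=C(C)CC[C@]1(O[Si](CC)(CC)CC)C(C)C
F6 | step 5 | cis-divinylcyclopropane with hydrogen at C6 (analogue of 14 without the methoxy group) | [C@@H]1(C2=C(C)CC[C@]2(O[Si](CC)(CC)CC)C(C)C)C[C@]1(C)/C=C/OC(=O)CC(C)C
F7 | step 5 | (1S,4S,10R)-4-(triethylsilyloxy)dauca-5,8-dien-10-yl 3-methylbutanoate | CC1=C[C@@H](OC(=O)CC(C)C)[C@@]2(C)CC[C@](O[Si](CC)(CC)CC)(C(C)C)C2=CC1
F8 | step 5 | (1S,4S,10R)-4-hydroxydauca-5,8-dien-10-yl 3-methylbutanoate | CC1=C[C@@H](OC(=O)CC(C)C)[C@@]2(C)CC[C@](O)(C(C)C)C2=CC1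
F9 | step 5 | 5,6-epoxy-4-hydroxydauc-8-en-10-yl 3-methylbutanoate (epoxide syn to the C4 hydroxyl) | CC1=C[C@@H](OC(=O)CC(C)C)[C@@]2(C)CC[C@](O)(C(C)C)[C@@]23O[C@H]3C1
F10 | step 5 | 4,6-dihydroxydauc-8-en-10-yl 3-methylbutanoate, 6-epimer (6-OH cis to H5) | CC1=C[C@@H](OC(=O)CC(C)C)[C@@]2(C)CC[C@](O)(C(C)C)[C@@H]2[C@@H](O)C1
F11 | step 5 | (1S,4S,5R,10R)-4-hydroxy-6-oxodauc-8-en-10-yl 3-methylbutanoate | CC1=C[C@@H](OC(=O)CC(C)C)[C@@]2(C)CC[C@](O)(C(C)C)[C@@H]2C(=O)C1
F12 | step 8 | (1S,4S,10R)-4-hydroxy-6-methoxydauca-5,8-dien-10-yl 3-methylbutanoate | CC1=C[C@@H](OC(=O)CC(C)C)[C@@]2(C)CC[C@](O)(C(C)C)C2=C(OC)C1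
F13 | step 8 | (1S,4S,10R)-4-(dimethylsilyloxy)-6-methoxydauca-5,8-dien-10-yl 3-methylbutanoate | CC1=C[C@@H](OC(=O)CC(C)C)[C@@]2(C)CC[C@](O[SiH](C)C)(C(C)C)C2=C(OC)C1
F14 | step 8 | oxasilolane bridging O4 and C6 through SiMe2 (C6 bears OMe; H5 and Si cis) | CC1=C[C@@H](OC(=O)CC(C)C)[C@@]2(C)CC[C@](O3)(C(C)C)[C@@H]2[C@]([Si]3(C)C)(OC)C1
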